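The ring is numbered so that C1 carries the methyl, C3 the pyranone and C4 the isopropyl group. The cyclohexene is read as a piperitone: C3 is treated as a latent ketone, which turns the C1=C2 alkene into an aldol-condensation retron and the C3–C4 bond into an acyl–alkene union. In one flask an acetyl radical from acetaldehyde adds to the prenyl terminus of sulcatone (C3–C4) and the resulting 1,5-diketone is cyclodehydrated (C1=C2), so a two-carbon acetyl unit is inserted between the ends of an acyclic C8 ketone. Dynamic kinetic resolution then fixes C4, and the pyranone is attached last through the piperityl cation, trans to isopropyl.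

Key step: step 1

Assumption: the (S)-BINAP/(R,R)-DPEN catalyst series in step 2 is assigned by analogy with the hydrogenation of 2-alkylcyclohexanones; if the sense of induction proves opposite, the mirror-image catalyst is used.

Step 1
Reactants: 1 6-methylhept-5-en-2-one (sulcatone); 2 acetaldehyde
Product: 4 racemic piperitone [3-methyl-6-(propan-2-yl)cyclohex-2-en-1-one], via diketone 3 (not isolated)
Conditions: 2 (5 equiv), HSCH2CO2Me (10 mol %), t-BuON=NOt-Bu (5 mol %), 1,4-dioxane, 60 °C, sealed vessel; evaporate excess 2; then KOH (20 mol %), EtOH, 70 °C
Reagents that add atoms: none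
Why: A thiyl radical abstracts the formyl hydrogen of 2, the nucleophilic acetyl radical adds to the less substituted alkene carbon of 1 (future C4) to give a tertiary radical that is quenched by the thiol (polarity-reversal catalysis), and base then closes the 1,5-diketone 3 by intramolecular aldol addition of the new acetyl methyl to the original methyl ketone followed by E1cB dehydration. The closest known reaction types are the radical-chain hydroacylation of unactivated alkenes by aldehydes and the aldol-condensation half of a Robinson annulation. The ring closes in the 6-(enolendo)-exo-trig mode. The only stereocenter (C4, alpha to the ketone) forms without control and is deliberately left racemic, because it is epimerisable and is set in step 2. The step needs regioselective acyl addition, secured by formation of the tertiary radical, and regioselective aldolisation, secured because the alternative closure would require attack on the ketone flanked by the isopropyl-bearing carbon.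

Step 2
Reactants: 4 racemic piperitone
Product: 5 (1S,6R)-3-methyl-6-(propan-2-yl)cyclohex-2-en-1-ol (cis-piperitol)
Conditions: H2 (8 atm), trans-RuCl2[(S)-BINAP][(R,R)-DPEN] (0.5 mol %), KOt-Bu (10 mol %), i-PrOH, 25 °C
Reagents that add atoms: none
Why: Noyori asymmetric hydrogenation under dynamic kinetic resolution, in which the alkoxide base should racemise the ketone through its enolate faster than the mismatched enantiomer is reduced, the C=O is reduced chemoselectively over the conjugated C=C, and the catalyst funnels both enantiomers into the cis alcohol with the (6R) isopropyl center.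

Step 3
Reactants: 6 4-hydroxy-6-methyl-2H-pyran-2-one (triacetic acid lactone); 7 benzaldehyde
Product: 9 4-hydroxy-6-[(E)-2-phenylethenyl]-2H-pyran-2-one, via aldol adduct 8 (not isolated)
Conditions: LiN(i-Pr)2 (2.3 equiv), THF, −78 °C; 7, −78 to 0 °C; aq. HCl; then TsOH·H2O (10 mol %), toluene, 90 °C
Reagents that add atoms: none
Why: The dianion of 6 reacts at its vinylogous 6-CH2 terminus in an aldol addition to benzaldehyde, and acid-catalysed dehydration of the benzylic alcohol should give the conjugated (E)-styryl group under thermodynamic control (vinylogous aldol condensation).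

Step 4
Reactants: 5 cis-piperitol; 9 4-hydroxy-6-[(E)-2-phenylethenyl]-2H-pyran-2-one
Product: 10 4-hydroxy-3-[(1R,6R)-3-methyl-6-(propan-2-yl)cyclohex-2-en-1-yl]-6-[(E)-2-phenylethenyl]-2H-pyran-2-one (target)
Conditions: Sc(OTf)3 (5 mol %), MgSO4, CH2Cl2–MeNO2, −10 to 20 °C
Reagents that add atoms: none
Why: Friedel–Crafts-type allylation, in which the Lewis acid ionises the allylic alcohol to the piperityl cation and the enolic C3 of the pyranone attacks its secondary terminus anti to the adjacent isopropyl group, so the new stereocenter should be set trans by the (6R) center whatever the carbinol configuration of 5.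

Compound list
1 | 6-methylhept-5-en-2-one (sulcatone) | CC(=O)CCC=C(C)C | starting material
2 | acetaldehyde | CC=O | starting material
3 | racemic 3-(propan-2-yl)heptane-2,6-dione | CC(=O)CCC(C(C)C)C(C)=O | intermediate
4 | racemic piperitone, 3-methyl-6-(propan-2-yl)cyclohex-2-en-1-one | CC1=CC(=O)C(C(C)C)CC1 | intermediate
5 | (1S,6R)-3-methyl-6-(propan-2-yl)cyclohex-2-en-1-ol (cis-piperitol) | CC1=C[C@@H](O)[C@@H](C(C)C)CC1 | intermediate
6 | 4-hydroxy-6-methyl-2H-pyran-2-one (triacetic acid lactone) | Cc1cc(O)cc(=O)o1 | starting material
7 | benzaldehyde | O=Cc1ccccc1 | starting material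
8 | racemic 4-hydroxy-6-(2-hydroxy-2-phenylethyl)-2H-pyran-2-one | O=c1cc(O)cc(CC(O)c2ccccc2)o1 | intermediate
9 | 4-hydroxy-6-[(E)-2-phenylethenyl]-2H-pyran-2-one | O=c1cc(O)cc(/C=C/c2ccccc2)o1 | intermediate
10 | 4-hydroxy-3-[(1R,6R)-3-methyl-6-(propan-2-yl)cyclohex-2-en-1-yl]-6-[(E)-2-phenylethenyl]-2H-pyran-2-one | CC1=C[C@H](c2c(O)cc(/C=C/c3ccccc3)oc2=O)[C@@H](C(C)C)CC1 | target

Total step count: 4
Longest linear sequence: 3 steps (step 1, step 2, step 4)

Steps most likely to fail

Step 1. The radical chain may be short on the trisubstituted, electron-rich alkene: the acyl radical adds slowly, and thiol–ene addition, aldehyde telomerisation or autoxidation can compete. The fallback sets out from 1 and makes the same C3–C4 bond by a polar route. Kondakov-type acylation of the alkene with acetic anhydride and ZnCl2 (CH2Cl2, 0 to 20 °C) should give the β,γ-unsaturated diketone 3-(prop-1-en-2-yl)heptane-2,6-dione F1. Hydrogenation of its 1,1-disubstituted alkene (H2, Pd/C, EtOAc) comes back to the route at diketone 3, which is cyclised to 4 with KOH in EtOH as in step 1.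

Step 4. The allyl cation may be lost by elimination to dienes; loss of the C4 proton gives an achiral 1,3-diene whose re-protonation would erode the enantiomeric purity. The acid may also close the 4-OH of the product onto the ring alkene. The fallback sets out from 5 and avoids free cations. Mitsunobu inversion with 4-nitrobenzoic acid (PPh3, diisopropyl azodicarboxylate, THF, 0 °C) should give (1R,6R)-3-methyl-6-(propan-2-yl)cyclohex-2-en-1-yl 4-nitrobenzoate F4. Tsuji–Trost C-allylation of 9 with F4 (Pd(PPh3)4, 5 mol %, THF, 40 °C) proceeds with double inversion, so net retention, at the less substituted allyl terminus and comes back to the route at 10.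

Step 2. Racemisation may be too slow relative to reduction, which would lower the enantiomeric purity, and the base may isomerise or condense the enone. The fallback sets out from 4 and replaces the dynamic process by a classical resolution. Reduction with LiBH(s-Bu)3 (THF, −78 °C) should give racemic cis-3-methyl-6-(propan-2-yl)cyclohex-2-en-1-ol F2. Kinetic resolution with Candida antarctica lipase B and vinyl acetate in hexane is expected to acylate the (1S) alcohol, giving (1S,6R)-3-methyl-6-(propan-2-yl)cyclohex-2-en-1-yl acetate F3 and leaving the (1R,6S) alcohol behind. Methanolysis of F3 (K2CO3 cat., MeOH) comes back to the route at 5; if the lipase prefers the other enantiomer, the unreacted alcohol is 5 itself.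

Further compounds
F1 | step 1 | racemic 3-(prop-1-en-2-yl)heptane-2,6-dione | CC(=O)CCC(C(C)=C)C(C)=O
F2 | step 2 | racemic cis-3-methyl-6-(propan-2-yl)cyclohex-2-en-1-ol | CC1=C[C@@H](O)[C@@H](C(C)C)CC1.CC1=C[C@H](O)[C@H](C(C)C)CC1
F3 | step 2 | (1S,6R)-3-methyl-6-(propan-2-yl)cyclohex-2-en-1-yl acetate | CC1=C[C@@H](OC(C)=O)[C@@H](C(C)C)CC1
F4 | step 4 | (1R,6R)-3-methyl-6-(propan-2-yl)cyclohex-2-en-1-yl 4-nitrobenzoate | CC1=C[C@H](OC(=O)c2ccc(cc2)[N+](=O)[O-])[C@@H](C(C)C)CC1
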